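At the time of reading, 4.0 d for theta and 8.0 d for zeta, the question is how many turns of its own clock each flask has had, so we build that clock from the earlier runs.

common to all: left-handed substrate 0.20 M; right-handed substrate 0.20 M
- maple: partner 0.30 M; catalyst 1.9 mM; temperature 10 °C; run made earlier
- ash: partner 0.30 M; catalyst 7.5 mM; temperature 25 °C; run made earlier
- theta: partner 0.300 M; catalyst 5.0 mM; temperature 25 °C; time 4.0 d
- zeta: partner 0.300 M; catalyst 1.5 mM; temperature 25 °C; time 8.0 d

- maple (time / d: left-handed product / %, left-handed substrate / %): 0.417: 5, 45; 0.625: 10, 41; 1.04: 15, 38; 1.67: 17, 36; 2.50: 23, 27; 4.00: 28, 21; 6.00: 35, 17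
- ash (time / d: left-handed product / %, left-handed substrate / %): 0.167: 22, 30; 0.417: 34, 19; 0.833: 39, 10; 1.25: 44, 8; 1.67: 45, 4; 2.00: 49, 2; 3.00: 48, 0

(standard deviation of a reading: 1.5 percentage points)

- which of the two ends with the higher amount of left-handed product, in percent of the left-handed substrate and right-handed substrate together charged ("neither" if they lie within 2 percentage points) (theta / zeta / neither)
- left-handed product at the end, in percent of the left-handed substrate and right-handed substrate together charged, theta
- left-handed product at the end, in percent of the left-handed substrate and right-handed substrate together charged, zeta

- catalyst is single-handed; left-handed substrate and right-handed substrate are mirror images of each other, charged as a racemate, each of them at the stated concentration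

In both runs the left-handed substrate lost reappears as left-handed product, so we take one partner per left-handed substrate, with product topping out at half of the total charge. We assume the rate goes as catalyst times partner times left-handed substrate, and solve it at both ends. At the start partner stands at 0.300 M; on our one-to-one count it tends in the tail to its excess, 0.100 M, and the decay there is pseudo-first-order. Joining the ends gives, with r and b the fractions of left-handed substrate and partner left, and s the tail rate:

ln(b/r) = s × time

The ash reading of 10% left-handed substrate at 0.833 d means r = 20.0% and b = 46.7%, so:

s = 1.02 d⁻¹ for ash

This s, the tail rate, is a reading with its scatter. Maple differs in both temperature and catalyst, so scaling s with catalyst is our assumption. It gives 0.678 d⁻¹ for theta and 0.203 d⁻¹ for zeta. The ladder of decay times of left-handed substrate, each one over its rate with partner as charged (start) or at the excess (tail), fastest first: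

theta, start: 0.492 d
theta, tail: 1.47 d
zeta, start: 1.64 d
zeta, tail: 4.93 d

Theta thus gets s × time = 2.71 and zeta 1.63. Our reckoning ends zeta at 46.2% and theta at 48.8%, so theta ends higher than zeta.

The forecast names theta, with 48.8% and 46.1%, and adds “The gap is modest and depends on catalyst order”.

The flasks give 47.2% for theta and 39.5% for zeta, so theta ends higher, with zeta 6.7 percentage points below our reckoning and theta 1.6 points below.

    partner + catalyst + left-handed substrate → catalyst + left-handed product (k = 67.4 M⁻² h⁻¹, Ea = 51.0 kJ mol⁻¹)
    2 partner → self-condensation product (k = 0.0284 M⁻¹ h⁻¹, Ea = 73.0 kJ mol⁻¹)
    partner + catalyst + right-handed substrate → catalyst + right-handed product (k = 1.01 M⁻² h⁻¹, Ea = 54.0 kJ mol⁻¹)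
    (constants at 25 °C)

At its end zeta holds 0.0549 M of self-condensation product, which took 0.110 M of partner, more than the excess. The neighbouring flask is theta with 0.075 M of partner, so partner is the limiting reagent, and left-handed substrate stands in excess by 0.125 M. The same clock gives s × time = 3.39, hence 18.4% of left-handed product. That flask gives 17.6%, with 0.86% of its partner left.

(The data stem from a simulated flask from invented constants; noise was put on by code.)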